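**Strategy**

1. Cuts: first the aryl O–Si bond of a protected phenol. Next O1–C2 of the dihydropyran, back to an (R)-epoxyprenyl phenol. Last C6–C7 and C8–C8a of benzene ring A, which splits the molecule into a four-carbon diene and an alkynyl ketone.
2. Enabling feature (chroman numbering O1, C2, C3, C4, C4a, C5–C8, C8a): around ring A, C8a(O)–C4a(CH2)–C5(OMe)–C6(H) is the C1–C4 pattern of a 2-alkyl-1,3-dioxygenated ketene-acetal butadiene, and C7(H)–C8(acyl) is a terminal ynone.
3. Forward: p-coumaric acid brings the 4-hydroxyphenyl ring and the E olefin and is turned into an enynone. Methyl acetoacetate and prenyl bromide are turned into an epoxide-bearing Brassard-type diene.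
4. Ring order: the phenol ring is bought. Ring A arises by [4+2] cycloaddition and loss of methanol, which also joins the two fragments. The dihydropyran closes last, in the same flask, by 6-endo opening of the epoxide.
5. Stereochemistry: C3 (R), the only stereocentre, is set by Shi epoxidation of the prenyl olefin. It is kept because only the C2–O bond of the epoxide is ever broken.

Key step: step 8

Remark on the chemistry: the D-fructose-derived ketone is assumed to give the (R)-epoxide, as its spiro transition-state model predicts for trisubstituted olefins. The enantiomeric ketone would be used if the sense proved opposite.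

**Route**

Step 1
Reactants: 1 (E)-4-hydroxycinnamic acid (p-coumaric acid)
Product: 2 (E)-3-(4-hydroxyphenyl)-N-methoxy-N-methylprop-2-enamide
Conditions: MeNHOMe·HCl, EDC·HCl, HOBt (cat.), i-Pr2NEt, DMF, 0 °C to rt
Reagents that add atoms: N,O-dimethylhydroxylamine hydrochloride, CNOC.Cl
Why: Carbodiimide amide coupling (Weinreb amide formation), in which the amine outcompetes the weakly nucleophilic phenol for the activated acid, so no prior protection is needed and the E olefin is untouched.

Step 2
Reactants: 2 (E)-3-(4-hydroxyphenyl)-N-methoxy-N-methylprop-2-enamide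
Product: 3 (E)-3-[4-(tert-butyldimethylsilyloxy)phenyl]-N-methoxy-N-methylprop-2-enamide
Conditions: TBSCl, imidazole, DMF, rt
Reagents that add atoms: tert-butyldimethylsilyl chloride, CC(C)(C)[Si](C)(C)Cl
Why: Standard imidazole-promoted silylation of a phenol, giving an aryl silyl ether that tolerates the Grignard reagent, the thermal cycloaddition and the catalytic sulfonic acid ahead but falls to fluoride at the end.

Step 3
Reactants: 3 (E)-3-[4-(tert-butyldimethylsilyloxy)phenyl]-N-methoxy-N-methylprop-2-enamide; 4 ethynylmagnesium bromide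
Product: 6 (E)-1-[4-(tert-butyldimethylsilyloxy)phenyl]pent-1-en-4-yn-3-one, via chelated tetrahedral magnesium adduct 5 (not isolated)
Conditions: THF, 0 °C; poured into aq NaHSO4 at 0 °C
Reagents that add atoms: none
Why: Weinreb ketone synthesis, in which the acetylide adds 1,2 and chelate 5 holds until the quench so no second addition occurs, while the cold acidic quench protonates the released amine before it can add to the terminal ynone.

Step 4
Reactants: 7 methyl acetoacetate; 8 prenyl bromide (1-bromo-3-methylbut-2-ene)
Product: 9 methyl 2-acetyl-5-methylhex-4-enoate (racemic)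
Conditions: K2CO3, acetone, reflux (slight excess of 7)
Reagents that add atoms: none
Why: Classical acetoacetic ester C-alkylation with a reactive allylic bromide under carbonate base, the excess of keto ester holding back dialkylation and the racemic centre being erased in the next step.

Step 5
Reactants: 9 methyl 2-acetyl-5-methylhex-4-enoate
Product: 11 methyl 3-methoxy-2-(3-methylbut-2-enyl)but-2-enoate (E/Z mixture), via dimethyl ketal 10 (not isolated)
Conditions: HC(OMe)3, H2SO4 (cat.), MeOH, rt; neutralisation, then distillation under reduced pressure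
Reagents that add atoms: trimethyl orthoformate, COC(OC)OC
Why: Acid-catalysed ketalisation with the orthoester as water scavenger, then loss of methanol from ketal 10 to the ester-conjugated enol ether, is the usual way to 2-alkyl-3-methoxycrotonates, and catalytic acid at room temperature should leave the trisubstituted olefin alone.

Step 6
Reactants: 11 methyl 3-methoxy-2-(3-methylbut-2-enyl)but-2-enoate
Product: 12 methyl 2-{[(2R)-3,3-dimethyloxiran-2-yl]methyl}-3-methoxybut-2-enoate (E/Z mixture at the enol ether)
Conditions: D-fructose-derived Shi ketone (1,2:4,5-di-O-isopropylidene-β-D-erythro-hexo-2,3-diulo-2,6-pyranose, 0.3 equiv), KHSO5 (as 2 KHSO5·KHSO4·K2SO4), K2CO3, Bu4NHSO4 (cat.), MeCN–CH2(OMe)2–aq Na2B4O7 buffer, 0 °C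
Reagents that add atoms: potassium peroxymonosulfate, [K+].[O-]S(=O)(=O)OO
Why: Shi asymmetric epoxidation, in which the electrophilic chiral dioxirane takes the isolated trisubstituted olefin in preference to the crowded, ester-deactivated tetrasubstituted enol ether, and its spiro transition state delivers oxygen to the face that makes the new centre (future C3) R.

Step 7
Reactants: 12 methyl 2-{[(2R)-3,3-dimethyloxiran-2-yl]methyl}-3-methoxybut-2-enoate
Product: 14 {[2-{[(2R)-3,3-dimethyloxiran-2-yl]methyl}-1,3-dimethoxybuta-1,3-dien-1-yl]oxy}trimethylsilane (Brassard-type diene), via lithium dienolate 13 (not isolated)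
Conditions: LiN(i-Pr)2, Me3SiCl (present from the start), THF, −78 °C; volatiles removed in vacuo, pentane, filtration under Ar; used crude at once
Reagents that add atoms: chlorotrimethylsilane, C[Si](C)(C)Cl
Why: Kinetic γ-deprotonation of a 3-methoxycrotonate and O-silylation of dienolate 13 is the standard entry to Brassard dienes, and the chlorosilane already present at −78 °C traps the dienolate before it or the amide base can touch the epoxide, whose stereocentre takes no part.

Step 8
Reactants: 14 {[2-{[(2R)-3,3-dimethyloxiran-2-yl]methyl}-1,3-dimethoxybuta-1,3-dien-1-yl]oxy}trimethylsilane; 6 (E)-1-[4-(tert-butyldimethylsilyloxy)phenyl]pent-1-en-4-yn-3-one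
Product: 17 (E)-3-[4-(tert-butyldimethylsilyloxy)phenyl]-1-[(3R)-3-hydroxy-5-methoxy-2,2-dimethyl-3,4-dihydro-2H-chromen-8-yl]prop-2-en-1-one, via cyclohexa-1,4-diene cycloadduct 15 (not isolated), via epoxyprenyl 2'-hydroxychalcone 16 (not isolated)
Conditions: toluene, rt to 50 °C; then dry CH2Cl2, camphor-10-sulfonic acid (cat.), 0 °C to rt, same flask
Reagents that add atoms: none
Why: Proposed new method: the CH2 terminus of ketene-acetal diene 14, its most nucleophilic carbon, attacks the unsubstituted alkyne carbon of 6 and the acetal carbon then bonds to the acyl-bearing alkyne carbon (asynchronous [4+2], or Mukaiyama–Michael addition followed by six-membered closure of the allenolate onto the dialkoxycarbenium ion), forming C6–C7 and C8–C8a and giving cyclohexa-1,4-diene 15 with a methyl silyl ketal at C8a. Acid ionises this ketal, loss of methanol and of a C6 proton aromatises ring A, and the liberated methanol takes the silyl group off the new oxygen to leave the ketone-chelated phenol 16. The same acid protonates the epoxide, whose C2–O bond is the weaker one because C2 is tertiary, and the phenol oxygen closes the dihydropyran ring in the 6-endo-tet mode (O1–C2). The closest known reactions are the benzannulation of Brassard dienes with alkynyl ketones or haloquinones and the Brønsted-acid cyclisation of ortho-(epoxyprenyl)phenols to 3-hydroxy-2,2-dimethylchromans; new here are an epoxide riding on the diene, a cross-conjugated enynone as dienophile and the merging of all three events into one operation. No lasting stereocentre is made: the C8a ketal centre vanishes on aromatisation, C2 carries two methyl groups, and C3 stays R because its C–O bond is never broken. The step needs head-to-tail regiochemistry (secured by the matched polarisation of diene and ynone), alkyne-over-alkene chemoselectivity (the terminal alkyne is unhindered, the styryl carbon is substituted and deactivated by the para-silyloxy donor) and 6-endo rather than 5-exo opening (secured by acid instead of base, by the gem-dimethyl carbon and by excluding water).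

Step 9
Reactants: 17 (E)-3-[4-(tert-butyldimethylsilyloxy)phenyl]-1-[(3R)-3-hydroxy-5-methoxy-2,2-dimethyl-3,4-dihydro-2H-chromen-8-yl]prop-2-en-1-one
Product: 18 (E)-1-[(3R)-3-hydroxy-5-methoxy-2,2-dimethyl-3,4-dihydro-2H-chromen-8-yl]-3-(4-hydroxyphenyl)prop-2-en-1-one (CNP0291031.2)
Conditions: Bu4NF, AcOH, THF, 0 °C
Reagents that add atoms: none
Why: Fluoride cleavage of an aryl silyl ether is fast because phenoxide leaves silicon readily, and the acetic acid buffer keeps the medium too mild to disturb the chalcone, the secondary alcohol or C3.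

**Compound list**

1 | (E)-4-hydroxycinnamic acid (p-coumaric acid) | O=C(O)/C=C/c1ccc(O)cc1 | starting material
2 | (E)-3-(4-hydroxyphenyl)-N-methoxy-N-methylprop-2-enamide | CON(C)C(=O)/C=C/c1ccc(O)cc1 | intermediate
3 | (E)-3-[4-(tert-butyldimethylsilyloxy)phenyl]-N-methoxy-N-methylprop-2-enamide | CON(C)C(=O)/C=C/c1ccc(O[Si](C)(C)C(C)(C)C)cc1 | intermediate
4 | ethynylmagnesium bromide | C#C[Mg]Br | starting material
5 | chelated tetrahedral magnesium adduct of 3 and 4 (formed in the flask, carbinol carbon racemic) | C#CC(O[Mg]Br)(N(C)OC)/C=C/c1ccc(O[Si](C)(C)C(C)(C)C)cc1 | intermediate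
6 | (E)-1-[4-(tert-butyldimethylsilyloxy)phenyl]pent-1-en-4-yn-3-one | C#CC(=O)/C=C/c1ccc(O[Si](C)(C)C(C)(C)C)cc1 | intermediate
7 | methyl acetoacetate | CC(=O)CC(=O)OC | starting material
8 | prenyl bromide (1-bromo-3-methylbut-2-ene) | CC(C)=CCBr | starting material
9 | methyl 2-acetyl-5-methylhex-4-enoate (racemic) | CC(=O)C(CC=C(C)C)C(=O)OC | intermediate
10 | methyl 2-(1,1-dimethoxyethyl)-5-methylhex-4-enoate (formed in the flask) | COC(=O)C(CC=C(C)C)C(C)(OC)OC | intermediate
11 | methyl 3-methoxy-2-(3-methylbut-2-enyl)but-2-enoate (E/Z mixture) | COC(=O)C(CC=C(C)C)=C(C)OC | intermediate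
12 | methyl 2-{[(2R)-3,3-dimethyloxiran-2-yl]methyl}-3-methoxybut-2-enoate | COC(=O)C(C[C@H]1OC1(C)C)=C(C)OC | intermediate
13 | lithium dienolate of 12 (formed in the flask) | COC(O[Li])=C(C[C@H]1OC1(C)C)C(=C)OC | intermediate
14 | {[2-{[(2R)-3,3-dimethyloxiran-2-yl]methyl}-1,3-dimethoxybuta-1,3-dien-1-yl]oxy}trimethylsilane | COC(O[Si](C)(C)C)=C(C[C@H]1OC1(C)C)C(=C)OC | intermediate
15 | (E)-1-[5-{[(2R)-3,3-dimethyloxiran-2-yl]methyl}-4,6-dimethoxy-6-(trimethylsilyloxy)cyclohexa-1,4-dien-1-yl]-3-[4-(tert-butyldimethylsilyloxy)phenyl]prop-2-en-1-one (formed in the flask, both ketal epimers) | COC1=C(C[C@H]2OC2(C)C)C(OC)(O[Si](C)(C)C)C(C(=O)/C=C/c2ccc(O[Si](C)(C)C(C)(C)C)cc2)=CC1 | intermediate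
16 | (E)-1-[3-{[(2R)-3,3-dimethyloxiran-2-yl]methyl}-2-hydroxy-4-methoxyphenyl]-3-[4-(tert-butyldimethylsilyloxy)phenyl]prop-2-en-1-one (formed in the flask) | COc1ccc(C(=O)/C=C/c2ccc(O[Si](C)(C)C(C)(C)C)cc2)c(O)c1C[C@H]1OC1(C)C | intermediate
17 | (E)-3-[4-(tert-butyldimethylsilyloxy)phenyl]-1-[(3R)-3-hydroxy-5-methoxy-2,2-dimethyl-3,4-dihydro-2H-chromen-8-yl]prop-2-en-1-one | COc1ccc(C(=O)/C=C/c2ccc(O[Si](C)(C)C(C)(C)C)cc2)c2c1C[C@@H](O)C(C)(C)O2 | intermediate
18 | (E)-1-[(3R)-3-hydroxy-5-methoxy-2,2-dimethyl-3,4-dihydro-2H-chromen-8-yl]-3-(4-hydroxyphenyl)prop-2-en-1-one (CNP0291031.2) | COc1ccc(C(=O)/C=C/c2ccc(O)cc2)c2c1C[C@@H](O)C(C)(C)O2 | target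

**Count and risks**

Total steps: 9 (three to the enynone, four to the diene, two after the union).
Longest linear sequence: 6 steps (steps 4 to 9, from methyl acetoacetate 7 to 18).

**Step 8 (bears the label "Proposed new method:").**
- What may go wrong:
  - premature opening of the epoxide by the ketene acetal or by silyl species during the thermal stage;
  - slow cycloaddition at the fully substituted acetal terminus while the enynone polymerises;
  - closure in the 5-exo instead of the 6-endo sense;
  - oxa-Michael closure of the chelated phenol onto the enone.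
- Fallback, all known chemistry, with ring A bought instead of built. It sets out from prenyl bromide 8. This C-alkylates commercial 2',4'-dihydroxyacetophenone (aq KOH) at the carbon between the two oxygens to give 1-[2,4-dihydroxy-3-(3-methylbut-2-enyl)phenyl]ethanone F1. MeI and K2CO3 in acetone methylate only the non-chelated hydroxyl, giving 1-[2-hydroxy-4-methoxy-3-(3-methylbut-2-enyl)phenyl]ethanone F2. Shi epoxidation follows with the same D-fructose-derived ketone, but under NaHCO3 buffering so that the chelated phenol stays protonated. It should give 1-[3-{[(2R)-3,3-dimethyloxiran-2-yl]methyl}-2-hydroxy-4-methoxyphenyl]ethanone F3. Camphor-10-sulfonic acid in CH2Cl2 closes F3 in the 6-endo sense to 1-[(3R)-3-hydroxy-5-methoxy-2,2-dimethyl-3,4-dihydro-2H-chromen-8-yl]ethanone F4. Here the ring closure can be examined on its own on a simple ketone. Claisen–Schmidt condensation of F4 with 4-hydroxybenzaldehyde (KOH, EtOH) comes back to the route at target 18.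

**Step 7.**
- What may go wrong:
  - intramolecular alkylation of the dienolate carbon by the neighbouring epoxide;
  - base-induced isomerisation of the epoxide followed by lactonisation onto the ester;
  - chloride opening of the epoxide by Me3SiCl and LiCl on warming;
  - protodesilylation of the ketene acetal on handling.
- Fallback, with the epoxide installed only after the benzannulation. It sets out from olefin 11. LiN(i-Pr)2 and Me3SiCl give {[1,3-dimethoxy-2-(3-methylbut-2-enyl)buta-1,3-dien-1-yl]oxy}trimethylsilane F5. Cycloaddition of F5 with enynone 6 in toluene gives the prenyl-substituted cyclohexa-1,4-diene cycloadduct F6. Catalytic camphor-10-sulfonic acid aromatises F6 to (E)-3-[4-(tert-butyldimethylsilyloxy)phenyl]-1-[2-hydroxy-4-methoxy-3-(3-methylbut-2-enyl)phenyl]prop-2-en-1-one (4-hydroxyderricin silyl ether) F7. Shi epoxidation of its only electron-rich olefin, under NaHCO3 buffering to spare the aryl silyl ether and keep the phenol neutral, comes back to the route at 16. In this variant 16 is isolated and then closed to 17 with the same acid. The detour also bypasses step 6, should its chemoselectivity or facial selectivity disappoint.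

**Step 3.**
- What may go wrong: conjugate addition of the liberated amine to the terminal ynone during the quench, or base-induced oligomerisation of the ynone before the acid reaches it.
- Fallback, by addition to an aldehyde and then oxidation, so that no amine is present when the ynone appears. It sets out from Weinreb amide 3. i-Bu2AlH (THF, −78 °C) reduces it to (E)-3-[4-(tert-butyldimethylsilyloxy)phenyl]prop-2-enal F8. Addition of 4 gives racemic (E)-1-[4-(tert-butyldimethylsilyloxy)phenyl]pent-1-en-4-yn-3-ol F9. MnO2 in CH2Cl2 oxidises this doubly activated alcohol and comes back to the route at 6.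

**Further compounds**

F1 | step 8 | 1-[2,4-dihydroxy-3-(3-methylbut-2-enyl)phenyl]ethanone | CC(=O)c1ccc(O)c(CC=C(C)C)c1O
F2 | step 8 | 1-[2-hydroxy-4-methoxy-3-(3-methylbut-2-enyl)phenyl]ethanone | COc1ccc(C(C)=O)c(O)c1CC=C(C)C
F3 | step 8 | 1-[3-{[(2R)-3,3-dimethyloxiran-2-yl]methyl}-2-hydroxy-4-methoxyphenyl]ethanone | COc1ccc(C(C)=O)c(O)c1C[C@H]1OC1(C)C
F4 | step 8 | 1-[(3R)-3-hydroxy-5-methoxy-2,2-dimethyl-3,4-dihydro-2H-chromen-8-yl]ethanone | COc1ccc(C(C)=O)c2c1C[C@@H](O)C(C)(C)O2
F5 | step 7 | {[1,3-dimethoxy-2-(3-methylbut-2-enyl)buta-1,3-dien-1-yl]oxy}trimethylsilane | COC(O[Si](C)(C)C)=C(CC=C(C)C)C(=C)OC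
F6 | step 7 | (E)-1-[4,6-dimethoxy-5-(3-methylbut-2-enyl)-6-(trimethylsilyloxy)cyclohexa-1,4-dien-1-yl]-3-[4-(tert-butyldimethylsilyloxy)phenyl]prop-2-en-1-one | COC1=C(CC=C(C)C)C(OC)(O[Si](C)(C)C)C(C(=O)/C=C/c2ccc(O[Si](C)(C)C(C)(C)C)cc2)=CC1
F7 | step 7 | (E)-3-[4-(tert-butyldimethylsilyloxy)phenyl]-1-[2-hydroxy-4-methoxy-3-(3-methylbut-2-enyl)phenyl]prop-2-en-1-one | COc1ccc(C(=O)/C=C/c2ccc(O[Si](C)(C)C(C)(C)C)cc2)c(O)c1CC=C(C)C
F8 | step 3 | (E)-3-[4-(tert-butyldimethylsilyloxy)phenyl]prop-2-enal | O=C/C=C/c1ccc(O[Si](C)(C)C(C)(C)C)cc1
F9 | step 3 | (E)-1-[4-(tert-butyldimethylsilyloxy)phenyl]pent-1-en-4-yn-3-ol (racemic) | C#CC(O)/C=C/c1ccc(O[Si](C)(C)C(C)(C)C)cc1
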